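A direct plan would carry the complete (2E,6E)-ester chain as a (Z)-allylic alcohol, epoxidise it (Sharpless) and make the epoxy triflate A1;
in one flask A1 would alkylate the methyl-side enolate of the silyloxy keto ester A2, ring B would close by Dieckmann condensation (dione enolate A3),
and ring A would close by attack of an enolate oxygen on the epoxide (A4); ester hydrolysis and desilylation would finish.
Weakness (a), the one-flask alkylation–Dieckmann–epoxide opening: only a steric bias decides which of the two oxygens of the unsymmetrical enolate A3 closes ring A,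
the kinetic enolate of A2 can equilibrate to the α-silyloxy ester side and erode C5, and both advanced fragments are staked on this one operation.
Weakness (b), the making of A2: a methallyl group would be added to a glycidate only to be ozonised, three steps for a six-carbon piece with one stereocentre.
Weakness (c), the end: cleavage of the methyl ester of A4 with excess Me3SnOH at 80 °C, run on the finished and epimerisable α-silyloxy ketone.

Plan of the new route (locants O1, C2, C3, C3a, C4–C7, C7a of the hexahydrobenzofuranone):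
The retrosynthesis cuts C3a–C4 (ring B) first, then O1–C7a (ring A), then C3–C3a, so that C3a and C7a are carried as an alkyne.
The alkyne lies between an epoxide-derived C2 carbinol (side chain attached) and a hydroxy ester whose C4–C6 and C5 stereocentre come intact from methyl (R)-glycidate.
Ring A arises first, by 5-endo-dig attack of the C2 hydroxyl on the alkyne with iodine delivered to C3a; ring B second, by acylation of C3a with the ester carbon that becomes C4.
The feature that allows this: the tetrasubstituted C3a=C7a bond shared by rings A and B bears O1 and C4 trans, so it is the anti-adduct of an oxygen and an acyl carbon to an alkyne to which the C2 hydroxyl is homopropargylic.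
O1 is bonded to C7a before any 1,3-dione exists, so no choice between two enol oxygens arises and each ring closes in a step of its own; the C4–C6 piece needs no masked ketone; the acid is freed by fluoride with the silyl ethers, so no ester hydrolysis is run on the finished ketol.

Key step: step 11

Assumption: 2-(trimethylsilyl)ethyl methacrylate is bought as a catalogue monomer, and propargylmagnesium bromide is made from propargyl bromide and magnesium just before use.

Step 1
Reactants: 1 methyl (2R)-oxirane-2-carboxylate (methyl (R)-glycidate); 2 prop-2-yn-1-ylmagnesium bromide (propargylmagnesium bromide)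
Product: 3 methyl (2R)-2-hydroxyhex-5-ynoate
Conditions: 2 (1.3 equiv), CuBr·SMe2 (10 mol%), THF/Et2O, −78 → −50 °C; aq NH4Cl
Reagents that add atoms: none
Why: Copper-catalysed SN2 opening of the glycidic ester at the unsubstituted C3 by the Grignard reagent (the allenyl/propargyl magnesium species couples through its γ-carbon to give the propargyl product) should outrun addition to the ester at −78 °C and leave the C2 stereocentre (R), the future C5, untouched.

Step 2
Reactants: 3 methyl (2R)-2-hydroxyhex-5-ynoate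
Product: 4 methyl (2R)-2-[(tert-butyldimethylsilyl)oxy]hex-5-ynoate
Conditions: TBSCl, imidazole, DMF, rt
Reagents that add atoms: tert-butyldimethylsilyl chloride, CC(C)(C)[Si](C)(C)Cl
Why: Corey silylation of the secondary alcohol occurs at oxygen only, so the stereocentre is retained and the hydroxyl is masked for the organolithium steps.

Step 3
Reactants: 5 neryl acetate, (2Z)-3,7-dimethylocta-2,6-dien-1-yl acetate
Product: 6 (2Z,6E)-8-hydroxy-3,7-dimethylocta-2,6-dien-1-yl acetate
Conditions: SeO2 (10 mol%), t-BuOOH, salicylic acid (10 mol%), CH2Cl2, rt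
Reagents that add atoms: tert-butyl hydroperoxide, CC(C)(C)OO
Why: Catalytic SeO2 allylic oxidation (ene reaction then [2,3]-sigmatropic shift) should hydroxylate the (E)-methyl group of the electron-rich terminal alkene with retention of geometry, the 2,3-alkene being deactivated by the allylic acetate.

Step 4
Reactants: 6 (2Z,6E)-8-hydroxy-3,7-dimethylocta-2,6-dien-1-yl acetate
Product: 7 (2Z,6E)-8-bromo-3,7-dimethylocta-2,6-dien-1-yl acetate
Conditions: CBr4, PPh3, CH2Cl2, 0 °C
Reagents that add atoms: carbon tetrabromide, BrC(Br)(Br)Br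
Why: Appel reaction: SN2 displacement of the oxyphosphonium group gives the primary allylic bromide without touching the acetate or either alkene geometry.

Step 5
Reactants: 7 (2Z,6E)-8-bromo-3,7-dimethylocta-2,6-dien-1-yl acetate; 8 allylmagnesium bromide
Product: 9 (2Z,6E)-3,7-dimethylundeca-2,6,10-trien-1-ol
Conditions: 8 (3.5 equiv), THF, −78 → 0 °C; aq NH4Cl
Reagents that add atoms: none
Why: SN2 allyl–allyl coupling of the Grignard reagent at the primary allylic bromide adds the three-carbon tail, and the excess reagent removes the acetate by double addition, leaving the 2Z and 6E alkenes unchanged.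

Step 6
Reactants: 9 (2Z,6E)-3,7-dimethylundeca-2,6,10-trien-1-ol; 10 2-(trimethylsilyl)ethyl methacrylate
Product: 11 2-(trimethylsilyl)ethyl (2E,6E,10Z)-12-hydroxy-2,6,10-trimethyldodeca-2,6,10-trienoate
Conditions: 10 (8 equiv), second-generation Hoveyda–Grubbs catalyst RuCl2(=CH-C6H4-2-Oi-Pr)(H2IMes) (5 mol%; H2IMes = 1,3-dimesitylimidazolidin-2-ylidene), CH2Cl2, 40 °C
Reagents that add atoms: none
Why: Olefin cross-metathesis of the only monosubstituted alkene with the 1,1-disubstituted acrylate should give the thermodynamically favoured (E)-2-methyl-2-enoate, the trisubstituted alkenes do not engage the ruthenium carbene, and the 2-(trimethylsilyl)ethyl ester is chosen so that the acid can later be freed by fluoride.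

Step 7
Reactants: 11 2-(trimethylsilyl)ethyl (2E,6E,10Z)-12-hydroxy-2,6,10-trimethyldodeca-2,6,10-trienoate
Product: 12 2-(trimethylsilyl)ethyl (2E,6E)-9-[(2R,3S)-3-(hydroxymethyl)-2-methyloxiran-2-yl]-2,6-dimethylnona-2,6-dienoate
Conditions: Ti(Oi-Pr)4 (10 mol%), L-(+)-diethyl tartrate (12 mol%), t-BuOOH, 4 Å molecular sieves, CH2Cl2, −20 °C
Reagents that add atoms: tert-butyl hydroperoxide, CC(C)(C)OO
Why: Katsuki–Sharpless asymmetric epoxidation oxidises only the allylic-alcohol alkene, and L-(+)-tartrate on the (Z)-allylic alcohol (as in nerol → (2S,3R)-epoxide) should give the cis-epoxide with the CH carbon S and the quaternary carbon R; this oxygen stays on the CH carbon to the end and becomes O1.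

Step 8
Reactants: 12 2-(trimethylsilyl)ethyl (2E,6E)-9-[(2R,3S)-3-(hydroxymethyl)-2-methyloxiran-2-yl]-2,6-dimethylnona-2,6-dienoate; 4 methyl (2R)-2-[(tert-butyldimethylsilyl)oxy]hex-5-ynoate
Product: 15 methyl (2R)-2-[(tert-butyldimethylsilyl)oxy]-7-{(2S,3R)-3-[(3E,7E)-4,8-dimethyl-9-oxo-9-[2-(trimethylsilyl)ethoxy]nona-3,7-dien-1-yl]-3-methyloxiran-2-yl}hept-5-ynoate, via epoxy triflate 13 (not isolated), via lithium acetylide 14 (not isolated)
Conditions: 12: Tf2O, 2,6-lutidine, CH2Cl2, −78 °C, cold work-up; 4: LiN(SiMe3)2 (1.05 equiv), THF, −78 °C; then 13, DMPU, −78 → −40 °C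
Reagents that add atoms: none
Why: Triflation of the primary alcohol and SN2 displacement of the triflate by the lithium acetylide (alkylation of an acetylide with a 2,3-epoxy triflate) should be faster at −78 °C than attack on the epoxide or the esters, so C3–C3a forms with all three stereocentres untouched and the minor enantiomer of 12 ends as a separable diastereomer.

Step 9
Reactants: 15 methyl (2R)-2-[(tert-butyldimethylsilyl)oxy]-7-{(2S,3R)-3-[(3E,7E)-4,8-dimethyl-9-oxo-9-[2-(trimethylsilyl)ethoxy]nona-3,7-dien-1-yl]-3-methyloxiran-2-yl}hept-5-ynoate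
Product: 16 1-methyl 18-[2-(trimethylsilyl)ethyl] (2R,8S,9S,12E,16E)-2-[(tert-butyldimethylsilyl)oxy]-8,9-dihydroxy-9,13,17-trimethyloctadeca-12,16-dien-5-ynedioate
Conditions: HClO4 (5 mol%), THF/H2O (3:1), 0 °C → rt
Reagents that add atoms: water, O
Why: Acid-catalysed hydrolysis of the trisubstituted epoxide: water should enter at the tertiary carbon with inversion (borderline A-2 opening) while the C–O bond at the secondary carbon is kept, which gives the (8S,9S)-diol, that is the (S)-C2 and the (S)-carbinol of the target.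

Step 10
Reactants: 16 1-methyl 18-[2-(trimethylsilyl)ethyl] (2R,8S,9S,12E,16E)-2-[(tert-butyldimethylsilyl)oxy]-8,9-dihydroxy-9,13,17-trimethyloctadeca-12,16-dien-5-ynedioate
Product: 18 1-methyl 18-[2-(trimethylsilyl)ethyl] (2R,8S,9S,12E,16E)-2-[(tert-butyldimethylsilyl)oxy]-8-hydroxy-9,13,17-trimethyl-9-[(triethylsilyl)oxy]octadeca-12,16-dien-5-ynedioate, via bis(triethylsilyl) ether 17 (not isolated)
Conditions: Et3SiOTf (2.5 equiv), 2,6-lutidine, CH2Cl2, −78 → 0 °C; then pyridinium p-toluenesulfonate (0.2 equiv), MeOH/CH2Cl2, −10 °C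
Reagents that add atoms: triethylsilyl trifluoromethanesulfonate, CC[Si](CC)(CC)OS(=O)(=O)C(F)(F)F
Why: Exhaustive silylation followed by acid-catalysed methanolysis, in which the secondary triethylsilyl ether should be cleaved far faster than the tertiary one and the tert-butyldimethylsilyl ether is inert, leaves the C8 hydroxyl as the only free one; no stereocentre is touched.

Step 11
Reactants: 18 1-methyl 18-[2-(trimethylsilyl)ethyl] (2R,8S,9S,12E,16E)-2-[(tert-butyldimethylsilyl)oxy]-8-hydroxy-9,13,17-trimethyl-9-[(triethylsilyl)oxy]octadeca-12,16-dien-5-ynedioate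
Product: 19 methyl (2R)-2-[(tert-butyldimethylsilyl)oxy]-4-[(5S)-5-{(2S,5E,9E)-6,10-dimethyl-11-oxo-2-[(triethylsilyl)oxy]-11-[2-(trimethylsilyl)ethoxy]undeca-5,9-dien-2-yl}-3-iodo-4,5-dihydrofuran-2-yl]butanoate
Conditions: Ph3PAuNTf2 (3 mol%), N-iodosuccinimide (1.05 equiv), NaHCO3, CH2Cl2, −20 → 0 °C, dark
Reagents that add atoms: N-iodosuccinimide, O=C1CCC(=O)N1I
Why: The cationic gold complex coordinates the alkyne, the C8 hydroxyl of 18 (C2 of the target) attacks the distal alkyne carbon anti to gold to form O1–C7a, and the vinyl–gold bond at C3a is then cleaved by the iodonium source with retention (or the protodeaurated enol ether is iodinated at the same carbon) to give the β-iodo enol ether. The closest known reaction types are the gold-catalysed cycloisomerisation of homopropargylic alcohols to 2,3-dihydrofurans and the iodocyclisation of the same alcohols to 4-iodo-2,3-dihydrofurans. Ring A closes in the 5-endo-dig mode; the only other mode open to this oxygen would be a 4-exo-dig attack, and the tertiary oxygen is silylated, so O1 can end only on C7a. No stereocentre is formed: C2 and the side-chain carbinol keep the configurations set by the epoxidation and the hydrolysis. The selectivity needed is alkyne over the two trisubstituted alkenes and the enoate, which the π-acid should secure by activating only the alkyne while the single equivalent of N-iodosuccinimide is taken up at C3a. The anti relation of O1 and iodine puts the iodine cis to the C7 chain, exactly where C4 must later be attached.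

Step 12
Reactants: 19 methyl (2R)-2-[(tert-butyldimethylsilyl)oxy]-4-[(5S)-5-{(2S,5E,9E)-6,10-dimethyl-11-oxo-2-[(triethylsilyl)oxy]-11-[2-(trimethylsilyl)ethoxy]undeca-5,9-dien-2-yl}-3-iodo-4,5-dihydrofuran-2-yl]butanoate
Product: 21 2-(trimethylsilyl)ethyl (2E,6E,10S)-10-{(2S,5R)-5-[(tert-butyldimethylsilyl)oxy]-4-oxo-2,3,4,5,6,7-hexahydro-1-benzofuran-2-yl}-2,6-dimethyl-10-[(triethylsilyl)oxy]undeca-2,6-dienoate, via vinyllithium 20 (not isolated)
Conditions: n-BuLi (1.05 equiv), THF, −100 °C, 10 min; → −78 °C; aq NH4Cl at −78 °C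
Reagents that add atoms: none
Why: Parham-type cyclisation: iodine–lithium exchange at −100 °C gives the vinyllithium, whose 6-exo-trig attack on the tethered methyl ester (lithium hemiketal, ketone on work-up) should be faster than its fragmentation or attack on the hindered chain ester, so ring B closes with C4 as the vinylogous-ester carbonyl and C5 (R) carried in unchanged.

Step 13
Reactants: 21 2-(trimethylsilyl)ethyl (2E,6E,10S)-10-{(2S,5R)-5-[(tert-butyldimethylsilyl)oxy]-4-oxo-2,3,4,5,6,7-hexahydro-1-benzofuran-2-yl}-2,6-dimethyl-10-[(triethylsilyl)oxy]undeca-2,6-dienoate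
Product: 22 (2E,6E,10S)-10-hydroxy-10-[(2S,5R)-5-hydroxy-4-oxo-2,3,4,5,6,7-hexahydro-1-benzofuran-2-yl]-2,6-dimethylundeca-2,6-dienoic acid
Conditions: (Me2N)3S+ Me3SiF2− (tris(dimethylamino)sulfonium difluorotrimethylsilicate, 4 equiv), DMF, 0 °C → rt; aq NH4Cl
Reagents that add atoms: none
Why: Fluoride should cleave the two silyl ethers and trigger β-elimination of the 2-(trimethylsilyl)ethyl ester (ethene and fluorotrimethylsilane) under non-basic conditions, so ketol, tertiary alcohol and acid are freed in one operation with no stereocentre affected.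

## Compound list

1 | methyl (2R)-oxirane-2-carboxylate | COC(=O)[C@H]1CO1 | starting material
2 | prop-2-yn-1-ylmagnesium bromide (propargylmagnesium bromide) | C#CC[Mg]Br | starting material
3 | methyl (2R)-2-hydroxyhex-5-ynoate | COC(=O)[C@H](O)CCC#C | intermediate
4 | methyl (2R)-2-[(tert-butyldimethylsilyl)oxy]hex-5-ynoate | COC(=O)[C@H](O[Si](C)(C)C(C)(C)C)CCC#C | intermediate
5 | neryl acetate, (2Z)-3,7-dimethylocta-2,6-dien-1-yl acetate | CC(C)=CCC/C(C)=C\COC(C)=O | starting material
6 | (2Z,6E)-8-hydroxy-3,7-dimethylocta-2,6-dien-1-yl acetate | OC/C(C)=C/CC/C(C)=C\COC(C)=O | intermediate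
7 | (2Z,6E)-8-bromo-3,7-dimethylocta-2,6-dien-1-yl acetate | BrC/C(C)=C/CC/C(C)=C\COC(C)=O | intermediate
8 | allylmagnesium bromide | C=CC[Mg]Br | starting material
9 | (2Z,6E)-3,7-dimethylundeca-2,6,10-trien-1-ol | C=CCC/C(C)=C/CC/C(C)=C\CO | intermediate
10 | 2-(trimethylsilyl)ethyl methacrylate, 2-(trimethylsilyl)ethyl 2-methylprop-2-enoate | C=C(C)C(=O)OCC[Si](C)(C)C | starting material
11 | 2-(trimethylsilyl)ethyl (2E,6E,10Z)-12-hydroxy-2,6,10-trimethyldodeca-2,6,10-trienoate | C[Si](C)(C)CCOC(=O)/C(C)=C/CC/C(C)=C/CC/C(C)=C\CO | intermediate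
12 | 2-(trimethylsilyl)ethyl (2E,6E)-9-[(2R,3S)-3-(hydroxymethyl)-2-methyloxiran-2-yl]-2,6-dimethylnona-2,6-dienoate | C[Si](C)(C)CCOC(=O)/C(C)=C/CC/C(C)=C/CC[C@@]1(C)O[C@H]1CO | intermediate
13 | 2-(trimethylsilyl)ethyl (2E,6E)-2,6-dimethyl-9-[(2R,3S)-2-methyl-3-({[(trifluoromethyl)sulfonyl]oxy}methyl)oxiran-2-yl]nona-2,6-dienoate | C[Si](C)(C)CCOC(=O)/C(C)=C/CC/C(C)=C/CC[C@@]1(C)O[C@H]1COS(=O)(=O)C(F)(F)F | intermediate (not isolated)
14 | {(5R)-5-[(tert-butyldimethylsilyl)oxy]-6-methoxy-6-oxohex-1-yn-1-yl}lithium, the lithium acetylide of 4 | COC(=O)[C@H](O[Si](C)(C)C(C)(C)C)CCC#C[Li] | intermediate (not isolated)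
15 | methyl (2R)-2-[(tert-butyldimethylsilyl)oxy]-7-{(2S,3R)-3-[(3E,7E)-4,8-dimethyl-9-oxo-9-[2-(trimethylsilyl)ethoxy]nona-3,7-dien-1-yl]-3-methyloxiran-2-yl}hept-5-ynoate | C[Si](C)(C)CCOC(=O)/C(C)=C/CC/C(C)=C/CC[C@@]1(C)O[C@H]1CC#CCC[C@@H](O[Si](C)(C)C(C)(C)C)C(=O)OC | intermediate
16 | 1-methyl 18-[2-(trimethylsilyl)ethyl] (2R,8S,9S,12E,16E)-2-[(tert-butyldimethylsilyl)oxy]-8,9-dihydroxy-9,13,17-trimethyloctadeca-12,16-dien-5-ynedioate | C[Si](C)(C)CCOC(=O)/C(C)=C/CC/C(C)=C/CC[C@](C)(O)[C@@H](O)CC#CCC[C@@H](O[Si](C)(C)C(C)(C)C)C(=O)OC | intermediate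
17 | 1-methyl 18-[2-(trimethylsilyl)ethyl] (2R,8S,9S,12E,16E)-2-[(tert-butyldimethylsilyl)oxy]-9,13,17-trimethyl-8,9-bis[(triethylsilyl)oxy]octadeca-12,16-dien-5-ynedioate | C[Si](C)(C)CCOC(=O)/C(C)=C/CC/C(C)=C/CC[C@](C)(O[Si](CC)(CC)CC)[C@@H](O[Si](CC)(CC)CC)CC#CCC[C@@H](O[Si](C)(C)C(C)(C)C)C(=O)OC | intermediate (not isolated)
18 | 1-methyl 18-[2-(trimethylsilyl)ethyl] (2R,8S,9S,12E,16E)-2-[(tert-butyldimethylsilyl)oxy]-8-hydroxy-9,13,17-trimethyl-9-[(triethylsilyl)oxy]octadeca-12,16-dien-5-ynedioate | C[Si](C)(C)CCOC(=O)/C(C)=C/CC/C(C)=C/CC[C@](C)(O[Si](CC)(CC)CC)[C@@H](O)CC#CCC[C@@H](O[Si](C)(C)C(C)(C)C)C(=O)OC | intermediate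
19 | methyl (2R)-2-[(tert-butyldimethylsilyl)oxy]-4-[(5S)-5-{(2S,5E,9E)-6,10-dimethyl-11-oxo-2-[(triethylsilyl)oxy]-11-[2-(trimethylsilyl)ethoxy]undeca-5,9-dien-2-yl}-3-iodo-4,5-dihydrofuran-2-yl]butanoate | C[Si](C)(C)CCOC(=O)/C(C)=C/CC/C(C)=C/CC[C@](C)(O[Si](CC)(CC)CC)[C@@H]1CC(I)=C(CC[C@@H](O[Si](C)(C)C(C)(C)C)C(=O)OC)O1 | intermediate
20 | {(5S)-2-{(3R)-3-[(tert-butyldimethylsilyl)oxy]-4-methoxy-4-oxobutyl}-5-{(2S,5E,9E)-6,10-dimethyl-11-oxo-2-[(triethylsilyl)oxy]-11-[2-(trimethylsilyl)ethoxy]undeca-5,9-dien-2-yl}-4,5-dihydrofuran-3-yl}lithium, 19 with lithium in place of iodine | C[Si](C)(C)CCOC(=O)/C(C)=C/CC/C(C)=C/CC[C@](C)(O[Si](CC)(CC)CC)[C@@H]1CC([Li])=C(CC[C@@H](O[Si](C)(C)C(C)(C)C)C(=O)OC)O1 | intermediate (not isolated)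
21 | 2-(trimethylsilyl)ethyl (2E,6E,10S)-10-{(2S,5R)-5-[(tert-butyldimethylsilyl)oxy]-4-oxo-2,3,4,5,6,7-hexahydro-1-benzofuran-2-yl}-2,6-dimethyl-10-[(triethylsilyl)oxy]undeca-2,6-dienoate | C[Si](C)(C)CCOC(=O)/C(C)=C/CC/C(C)=C/CC[C@](C)(O[Si](CC)(CC)CC)[C@@H]1CC2=C(CC[C@@H](O[Si](C)(C)C(C)(C)C)C2=O)O1 | intermediate
22 | (2E,6E,10S)-10-hydroxy-10-[(2S,5R)-5-hydroxy-4-oxo-2,3,4,5,6,7-hexahydro-1-benzofuran-2-yl]-2,6-dimethylundeca-2,6-dienoic acid | C/C(=C\CC[C@](C)(O)[C@@H]1CC2=C(CC[C@@H](O)C2=O)O1)CC/C=C(\C)C(=O)O | target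

Total step count: 13. Longest linear sequence: 11 steps (steps 3 to 13, from neryl acetate).

Steps most likely to fail, each with one fallback:

Step 12. The β-oxygenated vinyllithium may fragment (anti β-elimination of the ring oxygen, which reopens ring A to an alkynyl alkoxide) or add to the chain ester before it reaches the methyl ester. The fallback sets out from 19 and comes back at 21. Selective reduction of the methyl ester with i-Bu2AlH (CH2Cl2, −78 °C) would give the aldehyde 2-(trimethylsilyl)ethyl (2E,6E,10S)-10-{(2S)-5-[(3R)-3-[(tert-butyldimethylsilyl)oxy]-4-oxobutyl]-4-iodo-2,3-dihydrofuran-2-yl}-2,6-dimethyl-10-[(triethylsilyl)oxy]undeca-2,6-dienoate F1. Nozaki–Hiyama–Kishi ring closure (CrCl2, NiCl2 (2 mol%), DMSO/THF, rt), whose vinylchromium intermediate neither eliminates nor attacks esters, would give the C4 carbinol 2-(trimethylsilyl)ethyl (2E,6E,10S)-10-{(2S,5R)-5-[(tert-butyldimethylsilyl)oxy]-4-hydroxy-2,3,4,5,6,7-hexahydro-1-benzofuran-2-yl}-2,6-dimethyl-10-[(triethylsilyl)oxy]undeca-2,6-dienoate F2 (either configuration at C4). Dess–Martin oxidation (NaHCO3, CH2Cl2) would then return to 21.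

Step 11. Iodo-etherification of the C12=C13 alkene by the free hydroxyl, or iodination of an alkene before the gold-triggered closure, may compete with the alkyne pathway. The fallback sets out from 18 and comes back at 19. Cycloisomerisation with Ph3PAuNTf2 alone (CH2Cl2, 0 °C) would give the enol ether methyl (2R)-2-[(tert-butyldimethylsilyl)oxy]-4-[(5S)-5-{(2S,5E,9E)-6,10-dimethyl-11-oxo-2-[(triethylsilyl)oxy]-11-[2-(trimethylsilyl)ethoxy]undeca-5,9-dien-2-yl}-4,5-dihydrofuran-2-yl]butanoate F3, which has no free hydroxyl left. Its enol ether carbon is by far the most electron-rich alkene position and would be iodinated by N-iodosuccinimide with 2,6-lutidine at −78 °C (addition, then loss of the proton), so that ring closure and halogenation are separated.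

Step 1. Addition of the Grignard reagent to the ester, or coupling through its allenyl terminus, may compete with epoxide opening. The fallback sets out from 1 and comes back at 4. Copper-catalysed opening of 1 with allylmagnesium bromide 8 (CuBr·SMe2, THF, −78 °C) would give methyl (2R)-2-hydroxyhex-5-enoate F4. Silylation (TBSCl, imidazole, DMF) would give methyl (2R)-2-[(tert-butyldimethylsilyl)oxy]hex-5-enoate F5. Ozonolysis (O3, CH2Cl2/MeOH, −78 °C; Me2S) would give methyl (2R)-2-[(tert-butyldimethylsilyl)oxy]-5-oxopentanoate F6. Ohira–Bestmann homologation (dimethyl (1-diazo-2-oxopropyl)phosphonate, K2CO3, MeOH) would then build the alkyne from the aldehyde and give 4.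

Further compounds

F1 | step 12 | 2-(trimethylsilyl)ethyl (2E,6E,10S)-10-{(2S)-5-[(3R)-3-[(tert-butyldimethylsilyl)oxy]-4-oxobutyl]-4-iodo-2,3-dihydrofuran-2-yl}-2,6-dimethyl-10-[(triethylsilyl)oxy]undeca-2,6-dienoate | C[Si](C)(C)CCOC(=O)/C(C)=C/CC/C(C)=C/CC[C@](C)(O[Si](CC)(CC)CC)[C@@H]1CC(I)=C(CC[C@@H](O[Si](C)(C)C(C)(C)C)C=O)O1
F2 | step 12 | 2-(trimethylsilyl)ethyl (2E,6E,10S)-10-{(2S,5R)-5-[(tert-butyldimethylsilyl)oxy]-4-hydroxy-2,3,4,5,6,7-hexahydro-1-benzofuran-2-yl}-2,6-dimethyl-10-[(triethylsilyl)oxy]undeca-2,6-dienoate (either configuration at C4) | C[Si](C)(C)CCOC(=O)/C(C)=C/CC/C(C)=C/CC[C@](C)(O[Si](CC)(CC)CC)[C@@H]1CC2=C(CC[C@@H](O[Si](C)(C)C(C)(C)C)C2O)O1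
F3 | step 11 | methyl (2R)-2-[(tert-butyldimethylsilyl)oxy]-4-[(5S)-5-{(2S,5E,9E)-6,10-dimethyl-11-oxo-2-[(triethylsilyl)oxy]-11-[2-(trimethylsilyl)ethoxy]undeca-5,9-dien-2-yl}-4,5-dihydrofuran-2-yl]butanoate | C[Si](C)(C)CCOC(=O)/C(C)=C/CC/C(C)=C/CC[C@](C)(O[Si](CC)(CC)CC)[C@@H]1CC=C(CC[C@@H](O[Si](C)(C)C(C)(C)C)C(=O)OC)O1
F4 | step 1 | methyl (2R)-2-hydroxyhex-5-enoate | COC(=O)[C@H](O)CCC=C
F5 | step 1 | methyl (2R)-2-[(tert-butyldimethylsilyl)oxy]hex-5-enoate | COC(=O)[C@H](O[Si](C)(C)C(C)(C)C)CCC=C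
F6 | step 1 | methyl (2R)-2-[(tert-butyldimethylsilyl)oxy]-5-oxopentanoate | COC(=O)[C@H](O[Si](C)(C)C(C)(C)C)CCC=O
A1 | direct plan | methyl (2E,6E)-2,6-dimethyl-9-[(2S,3R)-2-methyl-3-({[(trifluoromethyl)sulfonyl]oxy}methyl)oxiran-2-yl]nona-2,6-dienoate | COC(=O)/C(C)=C/CC/C(C)=C/CC[C@]1(C)O[C@@H]1COS(=O)(=O)C(F)(F)F
A2 | direct plan | methyl (2R)-2-[(tert-butyldimethylsilyl)oxy]-5-oxohexanoate | COC(=O)[C@H](O[Si](C)(C)C(C)(C)C)CCC(C)=O
A3 | direct plan | (4R)-4-[(tert-butyldimethylsilyl)oxy]-2-({(2R,3S)-3-[(3E,7E)-9-methoxy-4,8-dimethyl-9-oxonona-3,7-dien-1-yl]-3-methyloxiran-2-yl}methyl)cyclohexane-1,3-dione, enol form drawn | O=C1[C@H](O[Si](C)(C)C(C)(C)C)CCC(O)=C1C[C@H]2O[C@@]2(C)CC/C=C(\C)CC/C=C(\C)C(=O)OC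
A4 | direct plan | methyl (2E,6E,10S)-10-{(2S,5R)-5-[(tert-butyldimethylsilyl)oxy]-4-oxo-2,3,4,5,6,7-hexahydro-1-benzofuran-2-yl}-10-hydroxy-2,6-dimethylundeca-2,6-dienoate | C/C(=C\CC[C@](C)(O)[C@@H]1CC2=C(CC[C@@H](O[Si](C)(C)C(C)(C)C)C2=O)O1)CC/C=C(\C)C(=O)OC
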